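**Plan**

- Ring numbering: C1 is the carbonyl between C2–OMe and C6–hexaprenyl; C4 is the carbonyl between C3–H and C5–H. The quinone is taken back to hydroquinone 21, whose ring is cut at the C4–C5 bond to give dienylketene 20, which folds back to the four-membered carbinol 19.
- Enabling feature: C4 is a carbonyl flanked by two unsubstituted ring CH groups, and C5H=C6(hexaprenyl) is a 1,1-disubstituted vinyl terminus. C1(=O)–C2(OMe)=C3H–C4(=O) is the full carbon set of 3-methoxycyclobutenedione, so the strained four-membered ring can release a ketene at C4 that closes onto C5.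
- Further cuts: 19 at the carbinol–vinyl bond (methyl semisquarate 17 + vinyllithium 18); vinyl bromide 14 at C–Br (bromoboration of enyne 12); 12 at the alkyne–CH2 bond (hexaprenyl bromide 10 + ethynyl Grignard 11); the C30 chain at C12–C13 (two farnesyl units, sulfone coupling).
- Forward order: farnesyl + farnesyl → hexaprenol → bromide → skipped enyne → 2-bromo-1,4-diene; the derived vinyllithium adds to 17; thermolysis forms the only ring made (the six-membered carbocycle, step 11); Ag2O gives the quinone.
- Stereochemistry: the target has no stereocentre. Four E olefins come from the two (2E,6E)-farnesyl units; the fifth (C10=C11 of the head unit) comes from E-selective SeO2 oxidation. The later steps are chosen to leave olefin position and geometry untouched.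

Key step: step 11

Assumption: farnesyl acetate and farnesyl bromide are used as the pure (2E,6E) isomers, so every chain intermediate is all-E.

**Step 1**
Reactants: 1 (2E,6E)-farnesyl acetate
Product: 2 (2E,6E,10E)-12-hydroxy-3,7,11-trimethyldodeca-2,6,10-trien-1-yl acetate
Conditions: SeO2 (cat.), t-BuOOH, salicylic acid (cat.), CH2Cl2, 0 °C to rt
Reagents that add atoms: tert-butyl hydroperoxide, CC(C)(C)OO
Why: Catalytic SeO2 allylic oxidation (Riley-type; ene reaction then [2,3]-sigmatropic shift) should attack the terminal, most electron-rich and least hindered trisubstituted olefin at its E-methyl group, which sets the E geometry of the C10=C11 olefin, while the acetate deactivates the C2=C3 olefin.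

**Step 2**
Reactants: 2 (2E,6E,10E)-12-hydroxy-3,7,11-trimethyldodeca-2,6,10-trien-1-yl acetate
Product: 3 (2E,6E,10E)-12-bromo-3,7,11-trimethyldodeca-2,6,10-trien-1-yl acetate
Conditions: CBr4, PPh3, CH2Cl2, 0 °C
Reagents that add atoms: carbon tetrabromide, BrC(Br)(Br)Br
Why: The Appel reaction should convert the primary allylic alcohol into the bromide by SN2 displacement of the oxyphosphonium group under neutral conditions that spare the acetate and the olefin geometry.

**Step 3**
Reactants: 4 (2E,6E)-farnesyl bromide
Product: 5 (2E,6E)-farnesyl phenyl sulfone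
Conditions: PhSO2Na, DMF, rt
Reagents that add atoms: sodium benzenesulfinate, [Na+].[O-]S(=O)c1ccccc1
Why: S-alkylation of the sulfinate by the primary allylic bromide (SN2) should give the allylic sulfone with the 2E olefin unchanged.

**Step 4**
Reactants: 5 (2E,6E)-farnesyl phenyl sulfone; 3 (2E,6E,10E)-12-bromo-3,7,11-trimethyldodeca-2,6,10-trien-1-yl acetate
Product: 7 (2E,6E,10E,14E,18E)-3,7,11,15,19,23-hexamethyl-13-(phenylsulfonyl)tetracosa-2,6,10,14,18,22-hexaen-1-yl acetate (racemic), via lithiated sulfone 6 (not isolated)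
Conditions: n-BuLi, THF, −78 °C; then 3, THF/DMPU, −78 °C
Reagents that add atoms: none
Why: Allyl sulfone alkylation (Biellmann-type coupling): the sulfonyl-stabilised allyl anion should react at its α-carbon with the allylic bromide by SN2 much faster than with the acetate at −78 °C; the new sulfone-bearing stereocentre is racemic and is erased in step 5.

**Step 5**
Reactants: 7 (2E,6E,10E,14E,18E)-3,7,11,15,19,23-hexamethyl-13-(phenylsulfonyl)tetracosa-2,6,10,14,18,22-hexaen-1-yl acetate
Product: 9 all-E hexaprenol, via lithium alkoxide sulfone 8 (not isolated)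
Conditions: LiBHEt3 (excess), THF, 0 °C; then PdCl2(dppp) (cat.), 0 °C to rt
Reagents that add atoms: none
Why: LiBHEt3 should first cleave the acetate to a non-ionisable lithium alkoxide; zerovalent palladium formed from the divalent precatalyst PdCl2(dppp) then ionises the allylic sulfone to a syn π-allyl complex that takes hydride at its less substituted terminus (palladium-catalysed reductive desulfonylation, a Tsuji–Trost-type hydrogenolysis), restoring the E-trisubstituted olefin in place.

**Step 6**
Reactants: 9 all-E hexaprenol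
Product: 10 all-E hexaprenyl bromide
Conditions: PBr3, Et2O, −10 to 0 °C
Reagents that add atoms: phosphorus tribromide, BrP(Br)Br
Why: Bromination of the primary allylic alcohol with PBr3 (SN2 on the phosphite ester) at low temperature is the standard way to polyprenyl bromides and should retain the 2E geometry.

**Step 7**
Reactants: 10 all-E hexaprenyl bromide; 11 ethynylmagnesium bromide (HC≡CMgBr)
Product: 12 (4E,8E,12E,16E,20E)-5,9,13,17,21,25-hexamethylhexacosa-4,8,12,16,20,24-hexaen-1-yne
Conditions: HC≡CMgBr (excess), CuCl (cat.), THF, 0 to 50 °C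
Reagents that add atoms: none
Why: Copper-catalysed coupling of an alkynyl Grignard reagent with a primary allylic bromide should give the skipped enyne by attack at the unhindered CH2 terminus (SN2), the excess of 11 suppressing double alkylation.

**Step 8**
Reactants: 12 (4E,8E,12E,16E,20E)-5,9,13,17,21,25-hexamethylhexacosa-4,8,12,16,20,24-hexaen-1-yne
Product: 14 (4E,8E,12E,16E,20E)-2-bromo-5,9,13,17,21,25-hexamethylhexacosa-1,4,8,12,16,20,24-heptaene, via bromoalkenylborane 13 (not isolated)
Conditions: B-bromo-9-BBN, CH2Cl2, 0 °C; then AcOH, 0 °C to rt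
Reagents that add atoms: B-bromo-9-borabicyclo[3.3.1]nonane, BrB1C2CCCC1CCC2
Why: Syn-bromoboration of the terminal alkyne (Br to the internal carbon, boron to the terminus) is selective for terminal triple bonds over trisubstituted olefins, and protonolysis of the alkenyl C–B bond with AcOH should give the 2-bromo-1-alkene.

**Step 9**
Reactants: 15 dimethyl squarate
Product: 17 3-methoxycyclobut-3-ene-1,2-dione (methyl semisquarate), via hydroxycyclobutenone 16 (not isolated)
Conditions: LiAlH(Ot-Bu)3, THF, −78 °C; then conc. HCl, CH2Cl2, 0 °C to rt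
Reagents that add atoms: water, O
Why: 1,2-Hydride reduction of one squarate carbonyl, then acid-induced ionisation of the carbinol to an oxocarbenium ion that is hydrolysed with loss of methanol (1,3-carbonyl transposition), is the standard entry to semisquaric esters.

**Step 10**
Reactants: 14 (4E,8E,12E,16E,20E)-2-bromo-5,9,13,17,21,25-hexamethylhexacosa-1,4,8,12,16,20,24-heptaene; 17 3-methoxycyclobut-3-ene-1,2-dione
Product: 19 4-hydroxy-3-methoxy-4-[(4E,8E,12E,16E,20E)-5,9,13,17,21,25-hexamethylhexacosa-1,4,8,12,16,20,24-heptaen-2-yl]cyclobut-2-en-1-one (racemic), via vinyllithium 18 (not isolated)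
Conditions: t-BuLi (2 equiv), Et2O, −78 °C; then added to 17, THF, −78 °C; aq. NH4Cl, −78 °C
Reagents that add atoms: none
Why: Bromine–lithium exchange followed by 1,2-addition of the alkenyllithium (squarate-type addition) should occur at C2 of 17, the ketone carbonyl next to C–OMe, because the C1 carbonyl is deactivated as a vinylogous ester; the carbinol centre is racemic and is destroyed in step 11.

**Step 11**
Reactants: 19 4-hydroxy-3-methoxy-4-[(4E,8E,12E,16E,20E)-5,9,13,17,21,25-hexamethylhexacosa-1,4,8,12,16,20,24-heptaen-2-yl]cyclobut-2-en-1-one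
Product: 21 2-[(2E,6E,10E,14E,18E)-3,7,11,15,19,23-hexamethyltetracosa-2,6,10,14,18,22-hexaen-1-yl]-6-methoxybenzene-1,4-diol, via dienylketene 20 (not isolated)
Conditions: toluene (degassed), 110 °C, argon
Reagents that add atoms: none
Why: On heating, the cyclobutenone should undergo conrotatory 4π opening of its C1–C4 bond, the C4 hydroxyl turning outward (donor torquoselectivity) so that the alkenyl group turns inward and the (Z)-dienylketene 20 results; 6π electrocyclisation then joins the ketene carbon to the terminal CH2 of the 1,1-disubstituted vinyl group, and the cyclohexa-2,4-dienone formed enolises to hydroquinone 21. The closest known reaction type is the Moore-type thermal ring expansion of 4-alkenyl-4-hydroxycyclobutenones to hydroquinones. The six-membered ring closes by thermal disrotatory 6π electrocyclisation (formally 6-endo at the vinyl terminus), forming the bond between the future C4 carbonyl carbon and C5. No stereocentre is created: the carbinol centre of 19 is erased on aromatisation, and the isolated E olefins of the chain lie outside the pericyclic array. The step needs the ketene to close onto carbon and not onto the hydroxyl oxygen (butenolide formation), which the outward rotation of the hydroxyl secures; the 2,6-relationship of methoxy group and side chain is already fixed by the connectivity of 19, since the ketene carbon can reach only the vinyl CH2. Degassed solvent should keep the electron-rich hydroquinone from uncontrolled oxidation before step 12.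

**Step 12**
Reactants: 21 2-[(2E,6E,10E,14E,18E)-3,7,11,15,19,23-hexamethyltetracosa-2,6,10,14,18,22-hexaen-1-yl]-6-methoxybenzene-1,4-diol
Product: 22 2-[(2E,6E,10E,14E,18E)-3,7,11,15,19,23-hexamethyltetracosa-2,6,10,14,18,22-hexaen-1-yl]-6-methoxy-1,4-benzoquinone
Conditions: Ag2O, MgSO4, Et2O, rt, dark
Reagents that add atoms: none
Why: Two-electron dehydrogenation of the hydroquinone by monovalent silver (hydroquinone-to-quinone oxidation) runs under neutral, anhydrous conditions that should leave the skipped polyene untouched.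

**Compound list**

1 | (2E,6E)-farnesyl acetate | CC(=O)OC/C=C(\C)CC/C=C(\C)CCC=C(C)C | starting material
2 | (2E,6E,10E)-12-hydroxy-3,7,11-trimethyldodeca-2,6,10-trien-1-yl acetate | CC(=O)OC/C=C(\C)CC/C=C(\C)CC/C=C(\C)CO | intermediate
3 | (2E,6E,10E)-12-bromo-3,7,11-trimethyldodeca-2,6,10-trien-1-yl acetate | CC(=O)OC/C=C(\C)CC/C=C(\C)CC/C=C(\C)CBr | intermediate
4 | (2E,6E)-farnesyl bromide | BrC/C=C(\C)CC/C=C(\C)CCC=C(C)C | starting material
5 | (2E,6E)-farnesyl phenyl sulfone | O=S(=O)(C/C=C(\C)CC/C=C(\C)CCC=C(C)C)c1ccccc1 | intermediate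
6 | α-lithiated farnesyl phenyl sulfone (not isolated) | [Li]C(/C=C(\C)CC/C=C(\C)CCC=C(C)C)S(=O)(=O)c1ccccc1 | intermediate
7 | (2E,6E,10E,14E,18E)-3,7,11,15,19,23-hexamethyl-13-(phenylsulfonyl)tetracosa-2,6,10,14,18,22-hexaen-1-yl acetate (racemic) | CC(=O)OC/C=C(\C)CC/C=C(\C)CC/C=C(\C)CC(/C=C(\C)CC/C=C(\C)CCC=C(C)C)S(=O)(=O)c1ccccc1 | intermediate
8 | lithium alkoxide of 13-(phenylsulfonyl)hexaprenol (racemic, not isolated) | [Li]OC/C=C(\C)CC/C=C(\C)CC/C=C(\C)CC(/C=C(\C)CC/C=C(\C)CCC=C(C)C)S(=O)(=O)c1ccccc1 | intermediate
9 | all-E hexaprenol, (2E,6E,10E,14E,18E)-3,7,11,15,19,23-hexamethyltetracosa-2,6,10,14,18,22-hexaen-1-ol | OC/C=C(\C)CC/C=C(\C)CC/C=C(\C)CC/C=C(\C)CC/C=C(\C)CCC=C(C)C | intermediate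
10 | all-E hexaprenyl bromide | BrC/C=C(\C)CC/C=C(\C)CC/C=C(\C)CC/C=C(\C)CC/C=C(\C)CCC=C(C)C | intermediate
11 | ethynylmagnesium bromide | C#C[Mg]Br | starting material
12 | (4E,8E,12E,16E,20E)-5,9,13,17,21,25-hexamethylhexacosa-4,8,12,16,20,24-hexaen-1-yne | C#CC/C=C(\C)CC/C=C(\C)CC/C=C(\C)CC/C=C(\C)CC/C=C(\C)CCC=C(C)C | intermediate
13 | B-[(1Z)-2-bromoalkenyl]-9-BBN from 12 (Br and B cis, not isolated) | Br/C(C/C=C(\C)CC/C=C(\C)CC/C=C(\C)CC/C=C(\C)CC/C=C(\C)CCC=C(C)C)=C\B1C2CCCC1CCC2 | intermediate
14 | (4E,8E,12E,16E,20E)-2-bromo-5,9,13,17,21,25-hexamethylhexacosa-1,4,8,12,16,20,24-heptaene | C=C(Br)C/C=C(\C)CC/C=C(\C)CC/C=C(\C)CC/C=C(\C)CC/C=C(\C)CCC=C(C)C | intermediate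
15 | dimethyl squarate (3,4-dimethoxycyclobut-3-ene-1,2-dione) | COC1=C(OC)C(=O)C1=O | starting material
16 | 4-hydroxy-2,3-dimethoxycyclobut-2-en-1-one (racemic, not isolated) | COC1=C(OC)C(O)C1=O | intermediate
17 | 3-methoxycyclobut-3-ene-1,2-dione (methyl semisquarate) | COC1=CC(=O)C1=O | intermediate
18 | 2-lithio derivative of the heptaene of 14 (not isolated) | [Li]C(=C)C/C=C(\C)CC/C=C(\C)CC/C=C(\C)CC/C=C(\C)CC/C=C(\C)CCC=C(C)C | intermediate
19 | 4-hydroxy-3-methoxy-4-[(4E,8E,12E,16E,20E)-5,9,13,17,21,25-hexamethylhexacosa-1,4,8,12,16,20,24-heptaen-2-yl]cyclobut-2-en-1-one (racemic) | COC1=CC(=O)C1(O)C(=C)C/C=C(\C)CC/C=C(\C)CC/C=C(\C)CC/C=C(\C)CC/C=C(\C)CCC=C(C)C | intermediate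
20 | (Z)-dienylketene O=C=CH–C(OMe)=C(OH)–C(=CH2)–CH2R, ketenyl and alkenyl groups cis (not isolated) | O=C=C/C(OC)=C(/O)C(=C)C/C=C(\C)CC/C=C(\C)CC/C=C(\C)CC/C=C(\C)CC/C=C(\C)CCC=C(C)C | intermediate
21 | 2-hexaprenyl-6-methoxybenzene-1,4-diol (all-E) | COc1cc(O)cc(C/C=C(\C)CC/C=C(\C)CC/C=C(\C)CC/C=C(\C)CC/C=C(\C)CCC=C(C)C)c1O | intermediate
22 | 2-hexaprenyl-6-methoxy-1,4-benzoquinone (all-E) | COC1=CC(=O)C=C(C/C=C(\C)CC/C=C(\C)CC/C=C(\C)CC/C=C(\C)CC/C=C(\C)CCC=C(C)C)C1=O | target

**Step count and risks**

Total step count: 12. Longest linear sequence: 10 steps (steps 1, 2, 4, 5, 6, 7, 8, 10, 11, 12, from farnesyl acetate 1); steps 3 and 9 are convergent branches.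

Steps most likely to fail:

1. Step 10. The vinyllithium may be quenched by proton transfer from its own doubly allylic CH2 group before it adds. Part of the addition may also go to the vinylogous-ester carbonyl of 17, which would erode the regiochemistry that defines the 2,6-pattern. Fallback: the four-membered ring donor is given up and the chain is placed on an aromatic ring. Setting out from 10, 2-methoxyphenol is deprotonated with NaH in toluene and C-alkylated by 10 at its only free ortho position (Claisen-type ortho C-allylation of a phenoxide in a non-polar medium) to give 2-hexaprenyl-6-methoxyphenol F1. Para-oxidation of F1 with (KSO3)2NO (Fremy's salt, Teuber oxidation) in aqueous KH2PO4/acetone should then give the quinone, so the fallback comes back to the route at 22.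

2. Step 11. The free tertiary hydroxyl may ionise with loss of methanol, or turn inward and add to the ketene (lactonisation to a butenolide), in competition with the 6π closure. The free hydroquinone may also oligomerise at 110 °C. Fallback: the precursor is redesigned with a capped carbinol. Setting out from 19, silylation (Me3SiCl, Et3N, CH2Cl2, 0 °C) gives the trimethylsilyl ether of 19 F2. Its thermolysis in toluene at 110 °C (the silyloxy group again rotating outward) should give the mono-silylated hydroquinone, 3-methoxy-5-hexaprenyl-4-(trimethylsilyloxy)phenol F3. Cleavage of the aryl silyl ether with K2CO3 in MeOH brings the fallback back to the route at 21.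

3. Step 8. Traces of HBr or the Lewis-acidic borane may add to, or start cation–olefin cyclisation of, the trisubstituted olefins, and the skipped enyne may isomerise towards an allene during haloboration and protonolysis. Fallback: setting out from 12, nickel-catalysed α-selective hydroalumination (i-Bu2AlH, NiCl2(dppp) cat., THF, rt) gives the internal alkenylalane, diisobutyl(hexaprenyl-substituted vinyl)alane F4. Bromination of F4 with NBS at 0 °C comes back to the route at 14.

**Further compounds**

F1 | step 10 | 2-hexaprenyl-6-methoxyphenol (all-E) | COc1cccc(C/C=C(\C)CC/C=C(\C)CC/C=C(\C)CC/C=C(\C)CC/C=C(\C)CCC=C(C)C)c1O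
F2 | step 11 | 3-methoxy-4-(trimethylsilyloxy)-4-[(4E,8E,12E,16E,20E)-5,9,13,17,21,25-hexamethylhexacosa-1,4,8,12,16,20,24-heptaen-2-yl]cyclobut-2-en-1-one (racemic) | COC1=CC(=O)C1(O[Si](C)(C)C)C(=C)C/C=C(\C)CC/C=C(\C)CC/C=C(\C)CC/C=C(\C)CC/C=C(\C)CCC=C(C)C
F3 | step 11 | 3-methoxy-5-hexaprenyl-4-(trimethylsilyloxy)phenol (all-E) | COc1cc(O)cc(C/C=C(\C)CC/C=C(\C)CC/C=C(\C)CC/C=C(\C)CC/C=C(\C)CCC=C(C)C)c1O[Si](C)(C)C
F4 | step 8 | diisobutyl[(4E,8E,12E,16E,20E)-5,9,13,17,21,25-hexamethylhexacosa-1,4,8,12,16,20,24-heptaen-2-yl]alane | C=C([Al](CC(C)C)CC(C)C)C/C=C(\C)CC/C=C(\C)CC/C=C(\C)CC/C=C(\C)CC/C=C(\C)CCC=C(C)C
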